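Everything rests on cutting C7′=C8′ of ring B2 back to a vinyl group on C8a′ and an α-alkoxyallyl ketone on C4a′. One ring-closing metathesis closes ring B2 and, through tautomerisation of the resulting naphthalenone, delivers the C5′ naphthol as the only free hydroxyl, so the clustered oxygens on C6′, C5′ and peri C4′ emerge differentiated and C5′ can simply be methylated. The precursor is a pentasubstituted benzene (ring B1), built on the half A naphthalene by furan–acetylenedicarboxylate cycloaddition and ring opening; its two ester carbons become the vinyl group and the 2-(methoxymethoxy)but-3-enoyl chain, with C4′-O benzylated and C6′-O carried as a methoxymethyl ether.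

Key step: step 19

Remarks
- Locants: unprimed = half A naphthalene (C1 is the biaryl carbon), primed = half B naphthalene. Ar = 2,5-bis(benzyloxy)-4-methoxy-7-methylnaphthalen-1-yl (protected half A).
- Assumption: the target is specified without an axial descriptor, so the hindered C1–C1′ axis, which arises without control in step 8, is carried as a racemate; compounds 27 and 28 are therefore mixtures of two atropisomeric diastereomers.
- The C6′ oxygen is carried as a methoxymethyl (MOM) ether because the alkoxyallyl reagent is made by allylic lithiation, which an O-benzyl allyl ether would not survive (benzylic deprotonation and Wittig rearrangement).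
- Boronate 11 is taken to be a catalogue compound.

Step 1
Reactants: 1 methyl 2,4-dihydroxy-6-methylbenzoate (methyl orsellinate)
Product: 3 methyl 4-(benzyloxy)-2-methoxy-6-methylbenzoate, via 4-O-benzyl orsellinate 2 (not isolated)
Conditions: K2CO3, BnBr (1.05 equiv), acetone, 50 °C; then MeI (excess), reflux
Reagents that add atoms: benzyl bromide BrCc1ccccc1; iodomethane CI
Why: Williamson etherification in which the C4 hydroxyl, free of the hydrogen bond that ties the C2 hydroxyl to the ester, is alkylated first by one equivalent of benzyl bromide, after which the chelated C2 hydroxyl is methylated under forcing conditions.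

Step 2
Reactants: 3 methyl 4-(benzyloxy)-2-methoxy-6-methylbenzoate; 4 methyl (E)-but-2-enoate
Product: 5 methyl 6-(benzyloxy)-8-methoxy-3-methyl-1-oxo-1,2,3,4-tetrahydronaphthalene-2-carboxylate
Conditions: LiN(iPr)2, THF, −78 °C; then 4, −78 → 0 °C; 1 M HCl
Reagents that add atoms: none
Why: Tandem Michael–Dieckmann (Staunton–Weinreb-type) annulation in which the laterally lithiated ortho-toluate adds to the crotonate and the resulting ester enolate acylates on the aryl ester to close the six-membered ring, the C2/C3 stereocentres (formed without control, the product being largely enolised) being removed in steps 3 and 4.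

Step 3
Reactants: 5 methyl 6-(benzyloxy)-8-methoxy-3-methyl-1-oxo-1,2,3,4-tetrahydronaphthalene-2-carboxylate
Product: 6 6-(benzyloxy)-8-methoxy-3-methyl-3,4-dihydronaphthalen-1(2H)-one
Conditions: LiCl, H2O, DMSO, 150 °C
Reagents that add atoms: none
Why: Krapcho dealkoxycarbonylation (chloride attack on the ester methyl, then decarboxylation of the β-keto carboxylate) under neutral conditions that leave the benzyl and methyl aryl ethers untouched; C3 stays racemic and becomes sp2 in step 4.

Step 4
Reactants: 6 6-(benzyloxy)-8-methoxy-3-methyl-3,4-dihydronaphthalen-1(2H)-one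
Product: 8 6-(benzyloxy)-8-methoxy-3-methylnaphthalen-1-ol, via silyl enol ether 7 (not isolated)
Conditions: LiN(iPr)2, Me3SiCl, THF, −78 °C; then Pd(OAc)2 (1.1 equiv), MeCN, rt
Reagents that add atoms: none
Why: Saegusa–Ito dehydrogenation in which the only enolisable position (C2) is silylated, Pd(OAc)2 converts the silyl enol ether into the C2=C3 enone by β-hydride elimination, and this 4H-naphthalen-1-one tautomerises to the aromatic 1-naphthol without any electrophilic halogen that could attack the resorcinol-type ring.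

Step 5
Reactants: 8 6-(benzyloxy)-8-methoxy-3-methylnaphthalen-1-ol
Product: 9 1,6-bis(benzyloxy)-8-methoxy-3-methylnaphthalene
Conditions: BnBr, K2CO3, DMF, 60 °C
Reagents that add atoms: benzyl bromide BrCc1ccccc1
Why: Williamson etherification of the peri-hydrogen-bonded naphthol, for which the polar solvent and mild heating should suffice.

Step 6
Reactants: 9 1,6-bis(benzyloxy)-8-methoxy-3-methylnaphthalene
Product: 10 2,5-bis(benzyloxy)-1-bromo-4-methoxy-7-methylnaphthalene
Conditions: NBS, MeCN, 0 °C
Reagents that add atoms: N-bromosuccinimide O=C1CCC(=O)N1Br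
Why: Electrophilic aromatic bromination at C1, the α-position that is ortho to the C2 benzyloxy and para to the C4 methoxy group and therefore the most nucleophilic site of the 1,3-dialkoxynaphthalene ring.

Step 7
Reactants: 10 2,5-bis(benzyloxy)-1-bromo-4-methoxy-7-methylnaphthalene; 11 4,4,5,5-tetramethyl-2-(3-methylfuran-2-yl)-1,3,2-dioxaborolane
Product: 12 2-Ar-3-methylfuran
Conditions: Pd(OAc)2 (5 mol %), SPhos (10 mol %), K3PO4, 11 (1.8 equiv), toluene–H2O, 80 °C
Reagents that add atoms: none
Why: Suzuki–Miyaura coupling in which the dialkylbiarylphosphine ligand enables oxidative addition to the electron-rich ortho-substituted bromide and excess boronate offsets protodeboronation; the bond formed joins the naphthalene to a small five-membered heteroaryl, not to a second hindered arene.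

Step 8
Reactants: 12 2-Ar-3-methylfuran; 13 dimethyl but-2-ynedioate (dimethyl acetylenedicarboxylate)
Product: 15 dimethyl 3-Ar-6-hydroxy-4-methylbenzene-1,2-dicarboxylate, via oxanorbornadiene adduct 14 (not isolated)
Conditions: 13 (1.5 equiv), toluene, 90 °C; then BF3·OEt2 (0.3 equiv), 0 °C → rt
Reagents that add atoms: none
Why: Diels–Alder reaction of the furan with the symmetrical alkyne followed by Lewis-acid opening of the oxa-bridge, which ionises at the aryl-bearing bridgehead (tertiary, doubly allylic cation) and loses the other bridgehead proton, so the phenol necessarily ends up para to the aryl group and next to one ester; the bridgehead stereocentres of 14 vanish on aromatisation and the C1–C1′ axis forms as a racemate.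

Step 9
Reactants: 15 dimethyl 3-Ar-6-hydroxy-4-methylbenzene-1,2-dicarboxylate
Product: 16 4-Ar-2,3-bis(hydroxymethyl)-5-methylphenol
Conditions: LiAlH4, THF, 0 °C → rt
Reagents that add atoms: none
Why: Hydride reduction of both esters (the phenol is merely deprotonated), kept at or below room temperature so that the ortho-hydroxybenzylic alcohol is not hydrogenolysed.

Step 10
Reactants: 16 4-Ar-2,3-bis(hydroxymethyl)-5-methylphenol
Product: 17 (6-Ar-2,2,7-trimethyl-4H-1,3-benzodioxin-5-yl)methanol
Conditions: Me2C(OMe)2, TsOH·H2O (5 mol %), acetone, rt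
Reagents that add atoms: 2,2-dimethoxypropane COC(C)(C)OC
Why: Acid-catalysed ketalisation under equilibrating conditions should tie the phenol and the adjacent hydroxymethyl group into a six-membered 4H-1,3-benzodioxine, the ketal favoured for 3-hydroxy-1,2-bis(hydroxymethyl)arenes, leaving free only the hydroxymethyl group next to the biaryl axis.

Step 11
Reactants: 17 (6-Ar-2,2,7-trimethyl-4H-1,3-benzodioxin-5-yl)methanol
Product: 18 6-Ar-2,2,7-trimethyl-4H-1,3-benzodioxine-5-carbaldehyde
Conditions: Dess–Martin periodinane, pyridine, CH2Cl2, rt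
Reagents that add atoms: none
Why: Dess–Martin oxidation of a primary benzylic alcohol under pyridine buffering, which the acid-labile ketal and the benzyl ethers tolerate.

Step 12
Reactants: 18 6-Ar-2,2,7-trimethyl-4H-1,3-benzodioxine-5-carbaldehyde
Product: 19 6-Ar-5-ethenyl-2,2,7-trimethyl-4H-1,3-benzodioxine
Conditions: Ph3PCH3Br, KOtBu, THF, 0 °C → rt
Reagents that add atoms: methyltriphenylphosphonium bromide C[P+](c1ccccc1)(c1ccccc1)c1ccccc1.[Br-]
Why: Wittig methylenation with the small non-stabilised ylide, which reaches even a di-ortho-substituted benzaldehyde.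

Step 13
Reactants: 19 6-Ar-5-ethenyl-2,2,7-trimethyl-4H-1,3-benzodioxine
Product: 20 4-Ar-3-ethenyl-2-(hydroxymethyl)-5-methylphenol
Conditions: 1 M HCl, THF–MeOH, rt
Reagents that add atoms: none
Why: Mild aqueous-acid hydrolysis of the mixed aryl alkyl ketal, which is far more labile than the benzyl or methyl aryl ethers, at a temperature too low for ortho-quinone methide formation.

Step 14
Reactants: 20 4-Ar-3-ethenyl-2-(hydroxymethyl)-5-methylphenol
Product: 21 [3-Ar-6-(benzyloxy)-2-ethenyl-4-methylphenyl]methanol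
Conditions: BnBr, K2CO3, acetone, 50 °C
Reagents that add atoms: benzyl bromide BrCc1ccccc1
Why: Williamson etherification under carbonate base alkylates only the phenol, the primary alcohol being too weakly acidic to be deprotonated.

Step 15
Reactants: 21 [3-Ar-6-(benzyloxy)-2-ethenyl-4-methylphenyl]methanol
Product: 22 3-Ar-6-(benzyloxy)-2-ethenyl-4-methylbenzaldehyde
Conditions: Dess–Martin periodinane, pyridine, CH2Cl2, rt
Reagents that add atoms: none
Why: Dess–Martin oxidation of the primary benzylic alcohol, to which the styrene and the ethers are inert.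

Step 16
Reactants: 23 prop-2-en-1-ol (allyl alcohol)
Product: 24 3-(methoxymethoxy)prop-1-ene
Conditions: NaH, THF, 0 °C; MeOCH2Cl, 0 °C → rt; distillation
Reagents that add atoms: chloromethyl methyl ether COCCl
Why: O-Alkylation of the sodium alkoxide with the highly reactive α-chloro ether (Williamson-type acetal formation).

Step 17
Reactants: 22 3-Ar-6-(benzyloxy)-2-ethenyl-4-methylbenzaldehyde; 24 3-(methoxymethoxy)prop-1-ene
Product: 27 (1R,2R)-1-[3-Ar-6-(benzyloxy)-2-ethenyl-4-methylphenyl]-2-(methoxymethoxy)but-3-en-1-ol, via lithiated allyl ether 25 (not isolated), via allylborane 26 (not isolated)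
Conditions: 24 (1.6 equiv), s-BuLi, THF, −78 °C; (−)-Ipc2BOMe; BF3·OEt2; then 22, −78 °C → rt; NaOH, H2O2
Reagents that add atoms: none
Why: γ-Alkoxyallylboration of the Brown type, in which chelation-assisted allylic lithiation and boron trapping give the (Z)-γ-alkoxyallylborane that adds to the aldehyde through a chair six-membered transition state at its oxygen-bearing carbon only, giving the syn 2-alkoxy homoallylic alcohol (syn from the Z geometry, absolute sense from the isopinocampheyl groups, both centres being erased in steps 18 and 19).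

Step 18
Reactants: 27 (1R,2R)-1-[3-Ar-6-(benzyloxy)-2-ethenyl-4-methylphenyl]-2-(methoxymethoxy)but-3-en-1-ol
Product: 28 (2R)-1-[3-Ar-6-(benzyloxy)-2-ethenyl-4-methylphenyl]-2-(methoxymethoxy)but-3-en-1-one
Conditions: Dess–Martin periodinane, pyridine, CH2Cl2, 0 °C → rt
Reagents that add atoms: none
Why: Dess–Martin oxidation of the secondary benzylic alcohol under near-neutral, non-enolising conditions, so that the β,γ-double bond should not move into conjugation; the remaining C6′ stereocentre is of no consequence.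

Step 19
Reactants: 28 (2R)-1-[3-Ar-6-(benzyloxy)-2-ethenyl-4-methylphenyl]-2-(methoxymethoxy)but-3-en-1-one
Product: 30 2,4′,5-tris(benzyloxy)-4-methoxy-6′-(methoxymethoxy)-2′,7-dimethyl-[1,1′-binaphthalen]-5′-ol, via naphthalenone 29 (not isolated)
Conditions: second-generation Grubbs catalyst RuCl2(=CHPh)(PCy3)(H2IMes) (10 mol %), 1,4-benzoquinone (10 mol %), CH2Cl2 (0.005 M), 40 °C; then SiO2
Reagents that add atoms: none
Why: The ruthenium benzylidene should first engage the monosubstituted allylic-ether alkene (the vinyl group on C8a′ is flanked by two ortho substituents and initiates far more slowly), and the resulting alkylidene then undergoes intramolecular [2+2] cycloaddition and cycloreversion with the styrene, expelling ethene and forming C7′=C8′. The closest known reaction type is ring-closing metathesis of 1-(2-vinylaryl)but-3-en-1-ones to 2H-naphthalen-1-ones that aromatise to 1-naphthols. Ring B2 is closed as a six-membered carbocycle by ring-closing olefin metathesis between two terminal alkenes held ortho to each other on ring B1, after which the hydrogen on C6′ moves to the carbonyl oxygen (keto–enol tautomerisation driven by aromatisation, completed on silica gel); this erases the C6′ stereocentre, so no new stereocentre is formed. The selectivities needed are ring closure over cross-metathesis, secured by high dilution and the ortho pre-organisation, and metathesis over ruthenium-hydride migration of the allylic double bond into conjugation, suppressed by 1,4-benzoquinone. The position of the free hydroxyl is dictated by the substrate, since C5′ was the ketone carbon whereas C4′ and C6′ already carry their ethers.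

Step 20
Reactants: 30 2,4′,5-tris(benzyloxy)-4-methoxy-6′-(methoxymethoxy)-2′,7-dimethyl-[1,1′-binaphthalen]-5′-ol
Product: 31 2,4′,5-tris(benzyloxy)-4,5′-dimethoxy-6′-(methoxymethoxy)-2′,7-dimethyl-1,1′-binaphthalene
Conditions: MeI, K2CO3, DMF, 40 °C
Reagents that add atoms: iodomethane CI
Why: Williamson methylation of the only free hydroxyl group (C5′-OH), so no site selectivity is required.

Step 21
Reactants: 31 2,4′,5-tris(benzyloxy)-4,5′-dimethoxy-6′-(methoxymethoxy)-2′,7-dimethyl-1,1′-binaphthalene
Product: 32 2,4′,5-tris(benzyloxy)-4,5′-dimethoxy-2′,7-dimethyl-[1,1′-binaphthalen]-6′-ol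
Conditions: HCl (3 M in MeOH), THF, 40 °C
Reagents that add atoms: none
Why: Acid-catalysed methanolysis of the methoxymethyl acetal, to which aryl benzyl and aryl methyl ethers are stable.

Step 22
Reactants: 32 2,4′,5-tris(benzyloxy)-4,5′-dimethoxy-2′,7-dimethyl-[1,1′-binaphthalen]-6′-ol
Product: 33 4,5′-dimethoxy-2′,7-dimethyl-[1,1′-binaphthalene]-2,4′,5,6′-tetrol (target)
Conditions: H2 (1 atm), Pd/C (10 wt %), EtOAc–MeOH, rt
Reagents that add atoms: none
Why: Catalytic hydrogenolysis of the three aryl benzyl ethers over palladium at ambient pressure, conditions under which aryl methyl ethers and the naphthalene rings are untouched.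

Compound list
1 | methyl 2,4-dihydroxy-6-methylbenzoate (methyl orsellinate) | COC(=O)c1c(C)cc(O)cc1O | starting material
2 | methyl 4-(benzyloxy)-2-hydroxy-6-methylbenzoate | COC(=O)c1c(C)cc(OCc2ccccc2)cc1O | intermediate (not isolated)
3 | methyl 4-(benzyloxy)-2-methoxy-6-methylbenzoate | COC(=O)c1c(C)cc(OCc2ccccc2)cc1OC | intermediate
4 | methyl (E)-but-2-enoate | C/C=C/C(=O)OC | starting material
5 | methyl 6-(benzyloxy)-8-methoxy-3-methyl-1-oxo-1,2,3,4-tetrahydronaphthalene-2-carboxylate (diastereomer/enol mixture, racemic) | COC(=O)C1C(C)Cc2cc(OCc3ccccc3)cc(OC)c2C1=O | intermediate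
6 | 6-(benzyloxy)-8-methoxy-3-methyl-3,4-dihydronaphthalen-1(2H)-one (racemic) | CC1CC(=O)c2c(OC)cc(OCc3ccccc3)cc2C1 | intermediate
7 | {[6-(benzyloxy)-8-methoxy-3-methyl-3,4-dihydronaphthalen-1-yl]oxy}trimethylsilane (racemic) | CC1Cc2cc(OCc3ccccc3)cc(OC)c2C(O[Si](C)(C)C)=C1 | intermediate (not isolated)
8 | 6-(benzyloxy)-8-methoxy-3-methylnaphthalen-1-ol | Cc1cc(O)c2c(OC)cc(OCc3ccccc3)cc2c1 | intermediate
9 | 1,6-bis(benzyloxy)-8-methoxy-3-methylnaphthalene | Cc1cc(OCc2ccccc2)c2c(OC)cc(OCc3ccccc3)cc2c1 | intermediate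
10 | 2,5-bis(benzyloxy)-1-bromo-4-methoxy-7-methylnaphthalene | Cc1cc(OCc2ccccc2)c2c(OC)cc(OCc3ccccc3)c(Br)c2c1 | intermediate
11 | 4,4,5,5-tetramethyl-2-(3-methylfuran-2-yl)-1,3,2-dioxaborolane | Cc1ccoc1B1OC(C)(C)C(C)(C)O1 | starting material
12 | 2-[2,5-bis(benzyloxy)-4-methoxy-7-methylnaphthalen-1-yl]-3-methylfuran | Cc1ccoc1-c1c(OCc2ccccc2)cc(OC)c2c(OCc3ccccc3)cc(C)cc12 | intermediate
13 | dimethyl but-2-ynedioate | COC(=O)C#CC(=O)OC | starting material
14 | dimethyl 1-Ar-6-methyl-7-oxabicyclo[2.2.1]hepta-2,5-diene-2,3-dicarboxylate (racemic) | COC(=O)C1=C(C(=O)OC)C2(c3c(OCc4ccccc4)cc(OC)c4c(OCc5ccccc5)cc(C)cc34)OC1C=C2C | intermediate (not isolated)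
15 | dimethyl 3-Ar-6-hydroxy-4-methylbenzene-1,2-dicarboxylate (racemic axis) | COC(=O)c1c(O)cc(C)c(-c2c(OCc3ccccc3)cc(OC)c3c(OCc4ccccc4)cc(C)cc23)c1C(=O)OC | intermediate
16 | 4-Ar-2,3-bis(hydroxymethyl)-5-methylphenol (racemic axis) | OCc1c(O)cc(C)c(-c2c(OCc3ccccc3)cc(OC)c3c(OCc4ccccc4)cc(C)cc23)c1CO | intermediate
17 | (6-Ar-2,2,7-trimethyl-4H-1,3-benzodioxin-5-yl)methanol (racemic axis) | CC1(C)OCc2c(CO)c(-c3c(OCc4ccccc4)cc(OC)c4c(OCc5ccccc5)cc(C)cc34)c(C)cc2O1 | intermediate
18 | 6-Ar-2,2,7-trimethyl-4H-1,3-benzodioxine-5-carbaldehyde (racemic axis) | CC1(C)OCc2c(C=O)c(-c3c(OCc4ccccc4)cc(OC)c4c(OCc5ccccc5)cc(C)cc34)c(C)cc2O1 | intermediate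
19 | 6-Ar-5-ethenyl-2,2,7-trimethyl-4H-1,3-benzodioxine (racemic axis) | CC1(C)OCc2c(C=C)c(-c3c(OCc4ccccc4)cc(OC)c4c(OCc5ccccc5)cc(C)cc34)c(C)cc2O1 | intermediate
20 | 4-Ar-3-ethenyl-2-(hydroxymethyl)-5-methylphenol (racemic axis) | OCc1c(O)cc(C)c(-c2c(OCc3ccccc3)cc(OC)c3c(OCc4ccccc4)cc(C)cc23)c1C=C | intermediate
21 | [3-Ar-6-(benzyloxy)-2-ethenyl-4-methylphenyl]methanol (racemic axis) | OCc1c(OCc2ccccc2)cc(C)c(-c2c(OCc3ccccc3)cc(OC)c3c(OCc4ccccc4)cc(C)cc23)c1C=C | intermediate
22 | 3-Ar-6-(benzyloxy)-2-ethenyl-4-methylbenzaldehyde (racemic axis) | O=Cc1c(OCc2ccccc2)cc(C)c(-c2c(OCc3ccccc3)cc(OC)c3c(OCc4ccccc4)cc(C)cc23)c1C=C | intermediate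
23 | prop-2-en-1-ol | C=CCO | starting material
24 | 3-(methoxymethoxy)prop-1-ene | C=CCOCOC | intermediate
25 | [1-(methoxymethoxy)prop-2-en-1-yl]lithium | C=CC([Li])OCOC | intermediate (not isolated)
26 | [(Z)-3-(methoxymethoxy)prop-2-en-1-yl]bis[(1R,2S,3R,5R)-isopinocampheyl]borane, i.e. with the isopinocampheyl groups of (−)-Ipc2BOMe | COCO/C=C\CB([C@@H]1C[C@@H]2C[C@H]([C@H]1C)C2(C)C)[C@@H]1C[C@@H]2C[C@H]([C@H]1C)C2(C)C | intermediate (not isolated)
27 | (1R,2R)-1-[3-Ar-6-(benzyloxy)-2-ethenyl-4-methylphenyl]-2-(methoxymethoxy)but-3-en-1-ol (syn; two atropisomeric diastereomers) | C=C[C@@H](OCOC)[C@H](O)c1c(OCc2ccccc2)cc(C)c(-c2c(OCc3ccccc3)cc(OC)c3c(OCc4ccccc4)cc(C)cc23)c1C=C | intermediate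
28 | (2R)-1-[3-Ar-6-(benzyloxy)-2-ethenyl-4-methylphenyl]-2-(methoxymethoxy)but-3-en-1-one (two atropisomeric diastereomers) | C=C[C@@H](OCOC)C(=O)c1c(OCc2ccccc2)cc(C)c(-c2c(OCc3ccccc3)cc(OC)c3c(OCc4ccccc4)cc(C)cc23)c1C=C | intermediate
29 | (2R)-5-Ar-8-(benzyloxy)-2-(methoxymethoxy)-6-methylnaphthalen-1(2H)-one | Cc1cc(OCc2ccccc2)c2c(c1-c1c(OCc3ccccc3)cc(OC)c3c(OCc4ccccc4)cc(C)cc13)C=C[C@@H](OCOC)C2=O | intermediate (not isolated)
30 | 2,4′,5-tris(benzyloxy)-4-methoxy-6′-(methoxymethoxy)-2′,7-dimethyl-[1,1′-binaphthalen]-5′-ol (racemic axis) | Cc1cc(OCc2ccccc2)c2c(O)c(OCOC)ccc2c1-c1c(OCc2ccccc2)cc(OC)c2c(OCc3ccccc3)cc(C)cc12 | intermediate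
31 | 2,4′,5-tris(benzyloxy)-4,5′-dimethoxy-6′-(methoxymethoxy)-2′,7-dimethyl-1,1′-binaphthalene (racemic axis) | Cc1cc(OCc2ccccc2)c2c(OC)c(OCOC)ccc2c1-c1c(OCc2ccccc2)cc(OC)c2c(OCc3ccccc3)cc(C)cc12 | intermediate
32 | 2,4′,5-tris(benzyloxy)-4,5′-dimethoxy-2′,7-dimethyl-[1,1′-binaphthalen]-6′-ol (racemic axis) | Cc1cc(OCc2ccccc2)c2c(OC)c(O)ccc2c1-c1c(OCc2ccccc2)cc(OC)c2c(OCc3ccccc3)cc(C)cc12 | intermediate
33 | 4,5′-dimethoxy-2′,7-dimethyl-[1,1′-binaphthalene]-2,4′,5,6′-tetrol (racemic axis) | COc1cc(O)c(-c2c(C)cc(O)c3c(OC)c(O)ccc23)c2cc(C)cc(O)c12 | target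

Total step count: 22. Longest linear sequence: 21 steps (steps 1–15 and 17–22, from methyl orsellinate 1).

Steps most likely to fail

Step 19. The ruthenium alkylidene may be held in an unproductive chelate by the ketone or acetal oxygens, the doubly ortho-substituted styrene may fail to enter the ring closure so that intermolecular metathesis takes over, or a ruthenium hydride may shift the allylic double bond into conjugation before closure. The fallback inverts the order of oxidation and metathesis and sets out from alcohol 27, which has no acidic α-hydrogen and no carbonyl to chelate. It would be cyclised with the same catalyst to (1R,2R)-5-Ar-8-(benzyloxy)-2-(methoxymethoxy)-6-methyl-1,2-dihydronaphthalen-1-ol F1, handled without acid to avoid dehydration. Dess–Martin oxidation of this benzylic alcohol would then give naphthalenone 29, which tautomerises, and the route is rejoined at 30.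

Step 10. Ketalisation may lose site selectivity and bridge the two hydroxymethyl groups in a seven-membered ring instead of engaging the phenol. The fallback differentiates the two arms by steric hindrance and sets out from triol 16. Selective phenol benzylation (BnBr, K2CO3) would give [3-Ar-6-(benzyloxy)-4-methyl-1,2-phenylene]dimethanol F2. Low-temperature silylation with t-BuPh2SiCl and imidazole should take the hydroxymethyl group next to the benzyloxy group, the other being shielded by the twisted naphthyl group, giving the monosilyl ether [6-Ar-3-(benzyloxy)-2-({[tert-butyl(diphenyl)silyl]oxy}methyl)-5-methylphenyl]methanol F3. Dess–Martin oxidation would give 6-Ar-3-(benzyloxy)-2-({[tert-butyl(diphenyl)silyl]oxy}methyl)-5-methylbenzaldehyde F4, Wittig methylenation would give tert-butyl{[3-Ar-6-(benzyloxy)-2-ethenyl-4-methylphenyl]methoxy}diphenylsilane F5, and desilylation with Bu4NF rejoins the route at 21.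

Step 7. Protodeboronation of the 2-furylboronate may outrun transmetalation onto the hindered arylpalladium intermediate. The fallback builds the furan by addition and dehydration instead of cross-coupling and sets out from bromide 10. Bromine–lithium exchange (n-BuLi, THF, −78 °C) and 1,2-addition of the aryllithium to 3-methylfuran-2(5H)-one would give the lactol 2-Ar-3-methyl-2,5-dihydrofuran-2-ol F6. Acid-catalysed 1,4-dehydration (TsOH, toluene) aromatises it to furan 12, where the route is rejoined.

Further compounds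
F1 | step 19 | (1R,2R)-5-Ar-8-(benzyloxy)-2-(methoxymethoxy)-6-methyl-1,2-dihydronaphthalen-1-ol | O[C@H]1[C@H](OCOC)C=Cc2c(-c3c(OCc4ccccc4)cc(OC)c4c(OCc5ccccc5)cc(C)cc34)c(C)cc(OCc3ccccc3)c12
F2 | step 10 | [3-Ar-6-(benzyloxy)-4-methyl-1,2-phenylene]dimethanol | OCc1c(OCc2ccccc2)cc(C)c(-c2c(OCc3ccccc3)cc(OC)c3c(OCc4ccccc4)cc(C)cc23)c1CO
F3 | step 10 | [6-Ar-3-(benzyloxy)-2-({[tert-butyl(diphenyl)silyl]oxy}methyl)-5-methylphenyl]methanol | CC(C)(C)[Si](OCc1c(OCc2ccccc2)cc(C)c(-c2c(OCc3ccccc3)cc(OC)c3c(OCc4ccccc4)cc(C)cc23)c1CO)(c1ccccc1)c1ccccc1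
F4 | step 10 | 6-Ar-3-(benzyloxy)-2-({[tert-butyl(diphenyl)silyl]oxy}methyl)-5-methylbenzaldehyde | CC(C)(C)[Si](OCc1c(OCc2ccccc2)cc(C)c(-c2c(OCc3ccccc3)cc(OC)c3c(OCc4ccccc4)cc(C)cc23)c1C=O)(c1ccccc1)c1ccccc1
F5 | step 10 | tert-butyl{[3-Ar-6-(benzyloxy)-2-ethenyl-4-methylphenyl]methoxy}diphenylsilane | CC(C)(C)[Si](OCc1c(OCc2ccccc2)cc(C)c(-c2c(OCc3ccccc3)cc(OC)c3c(OCc4ccccc4)cc(C)cc23)c1C=C)(c1ccccc1)c1ccccc1
F6 | step 7 | 2-Ar-3-methyl-2,5-dihydrofuran-2-ol (racemic) | CC1=CCOC1(O)c1c(OCc2ccccc2)cc(OC)c2c(OCc3ccccc3)cc(C)cc12
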